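Notation: ring positions are written as locant plus half, for example C7(A) or C2(B). Half A is the methoxy-bearing naphthoquinone and half B is the naphthazarin.
Assumption: the target is defined without configuration at the hindered C8(A)–C2(B) axis, so it is prepared as the racemate; it contains no stereocentre.

## Structural features

- The target is built from two 1,4-naphthoquinones: half A is a 5-hydroxy-3-methoxy-7-methyl-1,4-naphthoquinone and half B is a 5,8-dihydroxy-3-methyl-1,4-naphthoquinone (a naphthazarin).
- The halves are joined by one bond from the benzenoid carbon C8(A) to the quinonoid carbon C2(B).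
- This bond carries four ortho substituents: the C7(A) methyl group and the ring-fusion carbon C8a(A) with its peri carbonyl C1(A) on one side, the C3(B) methyl group and the C1(B) carbonyl on the other. It is therefore a hindered, potentially stereogenic axis.
- There is no stereocentre, so no stereocentres stand next to each other; the stereocentres that appear on the way (a diarylmethine carbon, C1 of an indene) are later erased.
- Fragile groups: the C3(A) methoxy group is a vinylogous ester on a quinone and is sensitive to nucleophiles and to aqueous acid or base. The naphthazarin is redox-active, tautomeric and base-sensitive. Both quinones are therefore unveiled at the very end from per-methylated naphthalenes.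
- The real difficulty is the fourfold ortho-substituted axis combined with the unsymmetrical oxygen pattern of half A, whose five oxygens must be told apart. The methoxy group sits on C3(A), next to the C4(A) carbonyl that is chelated by the C5(A) hydroxyl.
- The key step exploits the position of C7(A) in the benzenoid ring of half A, between C6(A)–H and the axis carbon C8(A). Taking C7(A) out contracts that ring to the five-membered ring of a 3-arylindene. In the indene the aryl group has only C2–H as a neighbour on that side, so the fourth ortho substituent arrives with the inserted carbon.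
- As its tetramethyl ether, half B has four equivalent free positions, and in the final naphthazarin the two rings are equivalent by tautomerism. Both facts are used for regiocontrol.

## Logic of the disconnections

25 ⇒ 24. The three O–CH3 bonds at C5(A), C5(B) and C8(B) are cut. The free peri-hydroxyquinones are chelating and redox-active, so they are released last, and 24 is a neutral, robust precursor. The forward step must cleave only the ethers peri to a carbonyl and keep the C3(A) vinylogous ester.

24 ⇒ 23. The four quinone carbonyls are traced back to aryl methyl ethers. Quinones would not survive organometallic reagents, a carbene or a palladium coupling, so 23 carries every oxygen as a methyl ether. The forward oxidation must pick the para-related pair C1(A)/C4(A) and one para pair of half B, and leave the C3(A) and C5(A) methoxy groups.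

23 ⇒ 22. The C7(A)–CH3 bond is cut, because the carbon that is inserted in the key step arrives bearing chlorine. This reaches the product of the key step. The forward step is a cross-coupling at a hindered, electron-rich aryl chloride next to the axis.

22 ⇒ 19 + 20. The bonds C6(A)–C7(A) and C7(A)–C8(A) are cut and C7(A) is removed as a dihalocarbene carbon.
- The benzenoid ring contracts to an indene: indene C3 is C8(A), C2 is C6(A), and C1 with its methoxy group and hydrogen is C5(A).
- The methoxy groups on indene C4, C6 and C7 become those on C1(A), C3(A) and C4(A).
- One ortho substituent leaves the axis, and the biaryl bond becomes an aryl–alkene bond.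
- The forward step requires carbene addition only at C2=C3, no prior double-bond shift in 19, and departure of the endo chloride.

19 ⇒ 18. The O–CH3 bond at C1 is cut. The ether is needed because a free hydroxyl would react with the carbene. The forward methylation must avoid alkoxides and amines, since these cause a 1,3-proton shift in 3-aryl-1-indenols and their ethers.

18 ⇒ 17. The C1–H bond is cut (alcohol to ketone). The forward reduction must be 1,2-selective on an indenone.

17 ⇒ 15. The C2=C3 double bond is traced back to the saturated ketone, which is what a Friedel–Crafts ring closure delivers. The dehydrogenation must tolerate two very electron-rich arenes and a benzylic methyl group.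

15 ⇒ 14. The acyl–arene bond C1–C7a, which is C5(A)–C4a(A) of the target, is cut. This opens the five-membered ring to an acyclic diarylmethyl acyl donor. The forward acylation has to occur at the only position able to close a five-membered ring, which is activated by a single ortho methoxy group. It must not ionise the diarylmethyl–carbon bond.

14 ⇒ 11 + 12 (through 13). The bond between the diarylmethine carbon and the trimethoxyphenyl ring is cut; it is C8(A)–C8a(A) of the target. The molecule falls into the half B acceptor 11 and the purchasable bromide 12, whose substitution pattern fixes that of half A. The forward conjugate addition must reach a β-carbon screened by a doubly ortho-substituted aryl group.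

11 ⇒ 9 + 10. The alkylidene C=C bond is cut. This is a condensation between an aldehyde and the acidic methylene compound 10, and it needs only that the hindered formyl group of 9 condenses.

9 ⇒ 5. The C3(B)–CH3 bond is cut. An electrophile would not be directed reliably to the position between methyl and methoxy in a 2-methyl analogue of 3, because the unsubstituted ring offers two equally activated, less hindered sites. The methyl group is therefore introduced after the formyl group and under its direction. The forward step needs lithiation at the one C–H flanked by two directing groups.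

5 ⇒ 3. The C2(B)–CHO bond is cut; this carbon–carbon bond is the future axis bond. All four free positions of 3 are equivalent, so the forward formylation has no regiochemical choice and takes place at a position with only one ortho substituent.

3 ⇒ 1. The four O–CH3 bonds are cut and the oxidation level is returned to the quinone. This reaches the purchasable 1. The forward step must methylate the air-sensitive reduced form before it reoxidises.

## Other disconnections considered

Alternative 1: The cut runs through C1(B)–C8a(B) and C4(B)–C4a(B).
- Forward key step: the benzenoid ring of half B would come from p-benzoquinone A3 and its four quinonoid carbons from the bis(silyloxy)furan A2. A2 is the double silyl enol ether of the aryl(methyl)succinic anhydride A1. A2 would add as a diene across one double bond of A3, the oxygen-bridged adduct would open to the ene-dione, and the former quinone ring would enolise. This gives the naphthazarin A4 with half A still fully methylated.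
- In its favour: the naphthazarin appears at its final oxidation level with no oxidant and no protecting group on half B. The dienophile is symmetrical, so no regiochemical question arises. Only two steps would remain (oxidation of half A, cleavage of the C5(A) ether).
- Against it here: half A must be complete, with its C7(A) methyl group, before A1 can be made. The bond at C8(A) then has to be formed at a carbon already flanked by C7(A)–CH3 and the peri C1(A) methoxy group, so the hindrance is moved into the preparation of A1 and not avoided. Tetrasubstituted bis(silyloxy)furans are hydrolytically labile, and the twisted naphthyl group screens both faces of the diene. The late oxidation of half A would run beside a free naphthazarin that is easily over-oxidised.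
- Comparison on structure: the alternative completes half B last; the chosen plan completes half A last and obtains its whole benzenoid ring from a trimethoxyphenyl unit plus one inserted carbon.
- Comparison on mechanism: both use a concerted addition followed by a spontaneous reorganisation, and both have close known analogues; they are equal on this point.
- Comparison on step economy: the end game of the alternative is one step shorter and its treatment of half B is better. A separate synthesis of a fully substituted half A would probably make the total equal or longer.

Alternative 2: The cut runs through C4a(A)–C5(A) and C8(A)–C8a(A).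
- Forward key step: the quinone ring of half A would come from 2-bromo-6-methoxy-1,4-benzoquinone A6, and the carbons C5(A) to C8(A) from the vinylketene silyl acetal A5, which carries per-methylated half B on its terminal carbon and could be derived from 9. A5 would add to the brominated double bond of A6, the ketene acetal carbon bonding to the bromine-bearing carbon. Loss of HBr and of methanol would then aromatise the new ring to the quinone A7.
- In its favour: one step installs the benzenoid ring of half A with its methyl group, the free C5(A) hydroxyl, the quinone and the C3(A) methoxy group, all in the right places. Bromine directs the regiochemistry in a well-understood way. Only the oxidation of half B and the cleavage of two peri ethers would remain.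
- Against it here: the bond C8(A)–C8a(A) would form at a diene terminus that bears a twisted, doubly ortho-substituted naphthyl group, so the fourfold ortho-substituted axis is created in the most hindered bond-forming event possible. The diene needs a defined geometry with the aryl group outside. Stepwise Michael-type addition and electron transfer from the electron-rich naphthalene to the oxidising bromoquinone are plausible competing paths.
- Comparison on structure: both plans build half A around the axis carbon. The chosen plan first makes the aryl–carbon bond at an unhindered centre and inserts the flanking carbon afterwards.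
- Comparison on mechanism: regiocontrol is equally secure in both, by bromine here and by the ring-opening mechanism in the chosen plan.
- Comparison on step economy: the alternative is the better one. It is several steps shorter and needs neither a late cross-coupling nor an oxidation of half A. It is not chosen because its key bond formation is the least certain.

Alternative 3: The cut removes the quinonoid ring of half A through C4(A)–C4a(A), C1(A)–C2(A), C3(A)–C4(A) and C1(A)–C8a(A).
- Forward key step: irradiation of the biaryl diazoketone A8 would give an aryl ketene by Wolff rearrangement. Cycloaddition with methoxyethyne A9 would give a cyclobutenone, which would open to a dienylketene and close by six-electron electrocyclisation onto C8a(A). Tautomerisation would give the naphthol A10.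
- In its favour: the biaryl bond would be made early by cross-coupling onto a simple benzene, with only three ortho substituents. The C7(A) methyl group is present from the start. The annulation can occur only at the single free ortho position. The new C1(A) hydroxyl allows a mild para-oxidation to the quinone with the C3(A) methoxy group already in place.
- Against it here: A9 is volatile and unstable. The tetramethoxynaphthalene chromophore absorbs where the diazoketone does and is easily photo-oxidised. The electrocyclisation must take place at the carbon next to the bulky aryl group. Making A8 adds steps with diazomethane-type reagents.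
- Comparison on structure: both plans raise the axis from three to four ortho substituents only in the key step and are equal on this point. The alternative closes the quinonoid ring and the chosen plan closes the benzenoid ring.
- Comparison on mechanism: four consecutive pericyclic events against a carbene addition and one electrocyclic opening, so the alternative has more points of failure.
- Comparison on step economy: about equal. The alternative is better in that half A needs only a mild oxidant and no late palladium step.

Key step: step 10

## Steps

Step 1
Reactants: 1 naphthazarin (5,8-dihydroxynaphthalene-1,4-dione)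
Product: 3 1,4,5,8-tetramethoxynaphthalene, via naphthalene-1,4,5,8-tetrol 2 (not isolated)
Conditions: Na2S2O4, NaOH (aq), Bu4NBr, THF/H2O, rt, argon; then Me2SO4, rt
Reagents that add atoms: dimethyl sulfate, COS(=O)(=O)OC
Why: Reductive O-methylation: Na2S2O4 reduces the quinone to the air-sensitive tetraphenolate 2, which is methylated exhaustively in a phase-transfer Williamson etherification before it can reoxidise.

Step 2
Reactants: 3 1,4,5,8-tetramethoxynaphthalene
Product: 5 1,4,5,8-tetramethoxynaphthalene-2-carbaldehyde, via aryliminium chloride 4 (not isolated)
Conditions: POCl3, DMF, 65 °C; then ice/H2O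
Reagents that add atoms: N,N-dimethylformamide, CN(C)C=O; water, O
Why: Vilsmeier–Haack formylation; the four free positions of 3 are equivalent by symmetry, so only one monoaldehyde can form, and the iminium group of 4 deactivates the ring system against a second substitution.

Step 3
Reactants: 5 1,4,5,8-tetramethoxynaphthalene-2-carbaldehyde
Product: 9 1,4,5,8-tetramethoxy-3-methylnaphthalene-2-carbaldehyde, via lithium α-amino alkoxide 6 (not isolated), via 3-lithio α-amino alkoxide 7 (not isolated), via 3-methyl α-amino alkoxide 8 (not isolated)
Conditions: Me2NCH2CH2N(Me)Li (from Me2NCH2CH2NHMe, n-BuLi), THF, −20 °C; n-BuLi, −20 °C; MeI, −78 °C → rt; H2O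
Reagents that add atoms: iodomethane, CI
Why: Directed ortho-metalation through an in situ α-amino alkoxide: the lithium amide adds to the formyl group, which masks it and places a chelating diamine next to C3–H. This hydrogen is the only one flanked by two directing groups (the alkoxide and the 4-methoxy group), so lithiation and methylation occur there, and hydrolysis on work-up returns the aldehyde.

Step 4
Reactants: 9 1,4,5,8-tetramethoxy-3-methylnaphthalene-2-carbaldehyde; 10 Meldrum's acid (2,2-dimethyl-1,3-dioxane-4,6-dione)
Product: 11 2,2-dimethyl-5-[(1,4,5,8-tetramethoxy-3-methylnaphthalen-2-yl)methylidene]-1,3-dioxane-4,6-dione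
Conditions: piperidine (cat.), AcOH (cat.), toluene, 4 Å molecular sieves, 50 °C
Reagents that add atoms: none
Why: Knoevenagel condensation through the piperidine-derived iminium ion; the low pKa of Meldrum's acid lets even a doubly ortho-substituted, electron-rich aldehyde condense, and the symmetrical acceptor raises no question of alkene geometry.

Step 5
Reactants: 11 2,2-dimethyl-5-[(1,4,5,8-tetramethoxy-3-methylnaphthalen-2-yl)methylidene]-1,3-dioxane-4,6-dione; 12 1-bromo-2,4,5-trimethoxybenzene
Product: 14 racemic 2,2-dimethyl-5-[(1,4,5,8-tetramethoxy-3-methylnaphthalen-2-yl)(2,4,5-trimethoxyphenyl)methyl]-1,3-dioxane-4,6-dione, via (2,4,5-trimethoxyphenyl)magnesium bromide 13 (not isolated)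
Conditions: 12, Mg, THF, 50 °C; then 11, THF, −40 → 0 °C; HCl (aq, cold)
Reagents that add atoms: none
Why: Conjugate addition of an aryl Grignard reagent to an alkylidene Meldrum's acid, a very strong Michael acceptor whose carbonyl groups are shielded lactone-type esters, so 1,4-addition is the normal course. The new diarylmethine stereocentre forms as the racemate and is destroyed in step 7.

Step 6
Reactants: 14 racemic 2,2-dimethyl-5-[(1,4,5,8-tetramethoxy-3-methylnaphthalen-2-yl)(2,4,5-trimethoxyphenyl)methyl]-1,3-dioxane-4,6-dione
Product: 15 racemic 4,6,7-trimethoxy-3-(1,4,5,8-tetramethoxy-3-methylnaphthalen-2-yl)-2,3-dihydro-1H-inden-1-one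
Conditions: Sc(OTf)3 (10 mol %), MeNO2, 100 °C, high dilution
Reagents that add atoms: none
Why: Intramolecular Friedel–Crafts acylation with the Meldrum's acid unit as acyl donor under Lewis acid catalysis, with loss of acetone and CO2. The only position that can close a five-membered ring is C6–H of the trimethoxyphenyl group (ortho to a methoxy group), because both positions next to the tether on the naphthalene are substituted.

Step 7
Reactants: 15 racemic 4,6,7-trimethoxy-3-(1,4,5,8-tetramethoxy-3-methylnaphthalen-2-yl)-2,3-dihydro-1H-inden-1-one
Product: 17 4,6,7-trimethoxy-3-(1,4,5,8-tetramethoxy-3-methylnaphthalen-2-yl)-1H-inden-1-one, via lithium enolate 16 (not isolated)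
Conditions: LiN(i-Pr)2, THF, −78 °C; then PhS(Cl)=N-t-Bu, −78 °C → rt
Reagents that add atoms: none
Why: Mukaiyama dehydrogenation: the C2 enolate is sulfenylated by the sulfinimidoyl chloride trans to the aryl group, and the adduct undergoes syn-elimination with the cis C3–H at low temperature. The reagent is not an electron-transfer oxidant, so the electron-rich arenes and the benzylic methyl group are left alone.

Step 8
Reactants: 17 4,6,7-trimethoxy-3-(1,4,5,8-tetramethoxy-3-methylnaphthalen-2-yl)-1H-inden-1-one
Product: 18 racemic 4,6,7-trimethoxy-3-(1,4,5,8-tetramethoxy-3-methylnaphthalen-2-yl)-1H-inden-1-ol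
Conditions: NaBH4, CeCl3·7H2O, MeOH, −40 → 0 °C
Reagents that add atoms: none
Why: Luche reduction: CeCl3 in methanol turns borohydride into a hard alkoxyborohydride that attacks the carbonyl carbon (1,2-addition) and not the hindered, aryl-bearing β-carbon. C1 becomes a racemic stereocentre which, like any rotamer about the indene–naphthyl bond, is erased in step 10.

Step 9
Reactants: 18 racemic 4,6,7-trimethoxy-3-(1,4,5,8-tetramethoxy-3-methylnaphthalen-2-yl)-1H-inden-1-ol
Product: 19 racemic 1,4,6,7-tetramethoxy-3-(1,4,5,8-tetramethoxy-3-methylnaphthalen-2-yl)-1H-indene
Conditions: Me3OBF4, 2,6-di-tert-butyl-4-methylpyridine, CH2Cl2, 0 °C → rt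
Reagents that add atoms: trimethyloxonium tetrafluoroborate, C[O+](C)C.F[B-](F)(F)F
Why: O-Methylation with a Meerwein salt buffered by a hindered, non-nucleophilic pyridine. No alkoxide or amine base is present, which avoids the base-mediated 1,3-proton shift that would turn the indenol into the indanone or the ether into its enol-ether isomer.

Step 10
Reactants: 19 racemic 1,4,6,7-tetramethoxy-3-(1,4,5,8-tetramethoxy-3-methylnaphthalen-2-yl)-1H-indene; 20 sodium trichloroacetate
Product: 22 7-chloro-1,3,4,5-tetramethoxy-8-(1,4,5,8-tetramethoxy-3-methylnaphthalen-2-yl)naphthalene (half A numbering), via gem-dichlorocyclopropane adduct 21 (not isolated)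
Conditions: 20 (5 equiv, in portions), DME, 85 °C; then toluene, 110 °C if 21 persists; NaHCO3 (aq) work-up
Reagents that add atoms: none
Why: Thermal decarboxylation of 20 gives the trichloromethyl anion, which loses chloride to singlet dichlorocarbene under essentially neutral conditions. The electrophilic carbene adds stereospecifically to the strained, styrene-type C2=C3 bond of 19, bonding first to the less hindered C2 while positive charge builds at the aryl-bearing C3, and gives the gem-dichlorocyclopropane 21. A thermally allowed disrotatory electrocyclic opening of the cyclopropane, concerted with ionisation of the endo C–Cl bond, cleaves the former C2–C3 bond and leaves an allyl cation inside a new six-membered ring; loss of the proton from the methoxy-bearing carbon C5(A) aromatises it. The benzenoid ring of half A is thus closed by ring expansion (cyclopropyl-to-allyl cation rearrangement, a one-carbon insertion) and not by an end-to-end cyclisation, and the two new skeletal bonds are C6(A)–C7(A) and C7(A)–C8(A). The closest known reaction type is the dihalocarbene ring expansion of indenes to 2-halonaphthalenes. No stereocentre is created: C1 of 19 and the stereocentres of 21 become sp2 carbons, and the hindered axis forms as the racemate. The step needs site selectivity for the indene double bond over the two electron-rich arenes, which ring strain and the nucleophilic styrene character of that bond supply, and it needs 19 not to isomerise beforehand, which the base-free carbene source secures. The place of chlorine is fixed by the mechanism: the carbene carbon keeps its exo chlorine and becomes C7(A), the site of the methyl group.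

Step 11
Reactants: 22 7-chloro-1,3,4,5-tetramethoxy-8-(1,4,5,8-tetramethoxy-3-methylnaphthalen-2-yl)naphthalene (half A numbering)
Product: 23 1,3,4,5-tetramethoxy-7-methyl-8-(1,4,5,8-tetramethoxy-3-methylnaphthalen-2-yl)naphthalene (half A numbering)
Conditions: MeB(OH)2, Pd(OAc)2 (5 mol %), SPhos (10 mol %), K3PO4, toluene/H2O, 100 °C
Reagents that add atoms: methylboronic acid, CB(O)O
Why: Suzuki–Miyaura cross-coupling; the electron-rich dialkylbiarylphosphine gives a monoligated zerovalent palladium species that inserts into hindered, electron-rich aryl chlorides, and the methyl group is transferred without any β-hydride pathway.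

Step 12
Reactants: 23 1,3,4,5-tetramethoxy-7-methyl-8-(1,4,5,8-tetramethoxy-3-methylnaphthalen-2-yl)naphthalene (half A numbering)
Product: 24 8-(5,8-dimethoxy-3-methyl-1,4-dioxo-1,4-dihydronaphthalen-2-yl)-3,5-dimethoxy-7-methylnaphthalene-1,4-dione (half A numbering)
Conditions: (NH4)2Ce(NO3)6 (5–6 equiv), MeCN/H2O, 0 °C
Reagents that add atoms: water, O
Why: Oxidative demethylation of para-dimethoxyarenes by tetravalent cerium through arene radical cations and attack of water. In half A only the C1(A)/C4(A) pair is para-related, so the 3-methoxy-1,4-quinone results. In half B either ring may be oxidised, because both dimethoxyquinones give the same naphthazarin after step 13; the isomer written is the one expected from the more substituted, more strained ring.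

Step 13
Reactants: 24 8-(5,8-dimethoxy-3-methyl-1,4-dioxo-1,4-dihydronaphthalen-2-yl)-3,5-dimethoxy-7-methylnaphthalene-1,4-dione (half A numbering)
Product: 25 8'-hydroxy-3-methoxyisodiospyrin (racemic at the axis)
Conditions: BCl3 (excess), CH2Cl2, −78 → 0 °C; then H2O
Reagents that add atoms: none
Why: Lewis acid-mediated cleavage of aryl methyl ethers peri to a quinone carbonyl: BCl3 binds the carbonyl oxygen and forms a six-membered chelate with each peri oxygen, so chloride removes only those three methyl groups. The C3(A) methoxy group, a vinylogous ester that could form only a strained five-membered chelate, is retained at low temperature.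

## Compound list

1 | naphthazarin (5,8-dihydroxynaphthalene-1,4-dione) | O=C1C=CC(=O)c2c(O)ccc(O)c12 | starting material
2 | naphthalene-1,4,5,8-tetrol (leuco form, present as its sodium salt) | Oc1ccc(O)c2c(O)ccc(O)c12 | intermediate
3 | 1,4,5,8-tetramethoxynaphthalene | COc1ccc(OC)c2c(OC)ccc(OC)c12 | intermediate
4 | N,N-dimethyl-1-(1,4,5,8-tetramethoxynaphthalen-2-yl)methaniminium chloride | C[N+](C)=Cc1cc(OC)c2c(OC)ccc(OC)c2c1OC.[Cl-] | intermediate
5 | 1,4,5,8-tetramethoxynaphthalene-2-carbaldehyde | O=Cc1cc(OC)c2c(OC)ccc(OC)c2c1OC | intermediate
6 | lithium {[2-(dimethylamino)ethyl](methyl)amino}(1,4,5,8-tetramethoxynaphthalen-2-yl)methanolate (racemic) | [Li+].[O-]C(N(C)CCN(C)C)c1cc(OC)c2c(OC)ccc(OC)c2c1OC | intermediate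
7 | 3-lithio derivative of 6 (racemic) | [Li+].[O-]C(N(C)CCN(C)C)c1c([Li])c(OC)c2c(OC)ccc(OC)c2c1OC | intermediate
8 | lithium {[2-(dimethylamino)ethyl](methyl)amino}(1,4,5,8-tetramethoxy-3-methylnaphthalen-2-yl)methanolate (racemic) | [Li+].[O-]C(N(C)CCN(C)C)c1c(C)c(OC)c2c(OC)ccc(OC)c2c1OC | intermediate
9 | 1,4,5,8-tetramethoxy-3-methylnaphthalene-2-carbaldehyde | O=Cc1c(C)c(OC)c2c(OC)ccc(OC)c2c1OC | intermediate
10 | Meldrum's acid (2,2-dimethyl-1,3-dioxane-4,6-dione) | CC1(C)OC(=O)CC(=O)O1 | starting material
11 | 2,2-dimethyl-5-[(1,4,5,8-tetramethoxy-3-methylnaphthalen-2-yl)methylidene]-1,3-dioxane-4,6-dione | CC1(C)OC(=O)C(=Cc2c(C)c(OC)c3c(OC)ccc(OC)c3c2OC)C(=O)O1 | intermediate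
12 | 1-bromo-2,4,5-trimethoxybenzene | COc1cc(OC)c(Br)cc1OC | starting material
13 | (2,4,5-trimethoxyphenyl)magnesium bromide | COc1cc(OC)c([Mg]Br)cc1OC | intermediate
14 | racemic 2,2-dimethyl-5-[(1,4,5,8-tetramethoxy-3-methylnaphthalen-2-yl)(2,4,5-trimethoxyphenyl)methyl]-1,3-dioxane-4,6-dione | CC1(C)OC(=O)C(C(c2cc(OC)c(OC)cc2OC)c2c(C)c(OC)c3c(OC)ccc(OC)c3c2OC)C(=O)O1 | intermediate
15 | racemic 4,6,7-trimethoxy-3-(1,4,5,8-tetramethoxy-3-methylnaphthalen-2-yl)-2,3-dihydro-1H-inden-1-one | O=C1CC(c2c(C)c(OC)c3c(OC)ccc(OC)c3c2OC)c2c(OC)cc(OC)c(OC)c12 | intermediate
16 | lithium enolate of 15 (lithium 4,6,7-trimethoxy-1-(1,4,5,8-tetramethoxy-3-methylnaphthalen-2-yl)-1H-inden-3-olate, racemic) | [Li+].[O-]C1=CC(c2c(C)c(OC)c3c(OC)ccc(OC)c3c2OC)c2c(OC)cc(OC)c(OC)c12 | intermediate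
17 | 4,6,7-trimethoxy-3-(1,4,5,8-tetramethoxy-3-methylnaphthalen-2-yl)-1H-inden-1-one | O=C1C=C(c2c(C)c(OC)c3c(OC)ccc(OC)c3c2OC)c2c(OC)cc(OC)c(OC)c12 | intermediate
18 | racemic 4,6,7-trimethoxy-3-(1,4,5,8-tetramethoxy-3-methylnaphthalen-2-yl)-1H-inden-1-ol | OC1C=C(c2c(C)c(OC)c3c(OC)ccc(OC)c3c2OC)c2c(OC)cc(OC)c(OC)c12 | intermediate
19 | racemic 1,4,6,7-tetramethoxy-3-(1,4,5,8-tetramethoxy-3-methylnaphthalen-2-yl)-1H-indene | COC1C=C(c2c(C)c(OC)c3c(OC)ccc(OC)c3c2OC)c2c(OC)cc(OC)c(OC)c12 | intermediate
20 | sodium trichloroacetate | [Na+].[O-]C(=O)C(Cl)(Cl)Cl | starting material
21 | 1,1-dichloro-2,4,5,6-tetramethoxy-1a-(1,4,5,8-tetramethoxy-3-methylnaphthalen-2-yl)-1,1a,6,6a-tetrahydrocyclopropa[a]indene (racemic, cis-fused, configuration at C6 relative to the cyclopropane not controlled) | COC1C2C(Cl)(Cl)C2(c2c(C)c(OC)c3c(OC)ccc(OC)c3c2OC)c2c(OC)cc(OC)c(OC)c12 | intermediate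
22 | 7-chloro-1,3,4,5-tetramethoxy-8-(1,4,5,8-tetramethoxy-3-methylnaphthalen-2-yl)naphthalene (half A numbering; racemic axis) | COc1cc(OC)c2c(-c3c(C)c(OC)c4c(OC)ccc(OC)c4c3OC)c(Cl)cc(OC)c2c1OC | intermediate
23 | 1,3,4,5-tetramethoxy-7-methyl-8-(1,4,5,8-tetramethoxy-3-methylnaphthalen-2-yl)naphthalene (half A numbering; racemic axis) | COc1cc(OC)c2c(-c3c(C)c(OC)c4c(OC)ccc(OC)c4c3OC)c(C)cc(OC)c2c1OC | intermediate
24 | 8-(5,8-dimethoxy-3-methyl-1,4-dioxo-1,4-dihydronaphthalen-2-yl)-3,5-dimethoxy-7-methylnaphthalene-1,4-dione (half A numbering; racemic axis) | COC1=CC(=O)c2c(C3=C(C)C(=O)c4c(OC)ccc(OC)c4C3=O)c(C)cc(OC)c2C1=O | intermediate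
25 | 8'-hydroxy-3-methoxyisodiospyrin, 8-(5,8-dihydroxy-3-methyl-1,4-dioxo-1,4-dihydronaphthalen-2-yl)-5-hydroxy-3-methoxy-7-methylnaphthalene-1,4-dione (half A numbering; racemic axis) | COC1=CC(=O)c2c(C3=C(C)C(=O)c4c(O)ccc(O)c4C3=O)c(C)cc(O)c2C1=O | target

## Step count and least certain steps

Total step count: 13. Longest linear sequence: 13 steps (1 to 25); compounds 10, 12 and 20 are purchased and enter directly.

Step 10 (key step). Three processes could spoil it.
- Carbene transfer to the trisubstituted double bond may be slow, because its faces are partly screened by the twisted naphthyl group, and carbene may then be consumed by the electron-rich arenes.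
- The HCl released may ionise the allylic methyl ether, or an adventitious base may cause a double-bond shift before cyclopropanation, which would place chlorine on C6(A).
- The adduct may fail to open completely.
- Fallback, setting out from 17 and returning at 23: the one-carbon unit is delivered as a nucleophile that already carries the methyl group. Diphenylsulfonium ethylide (from Ph2S(Et)BF4 and LiN(i-Pr)2, DME, −78 °C) would add to the enone of 17 at C3 and close onto C2 in a Corey–Chaykovsky cyclopropanation. This gives the cyclopropyl ketone 2,4,5-trimethoxy-1-methyl-1a-(1,4,5,8-tetramethoxy-3-methylnaphthalen-2-yl)-1a,6a-dihydrocyclopropa[a]inden-6(1H)-one F1. Acid (TsOH, toluene, heat) would cleave the cyclopropane bond between the α-carbon and the aryl-bearing carbon and, after loss of a proton, give the naphthol 5,7,8-trimethoxy-3-methyl-4-(1,4,5,8-tetramethoxy-3-methylnaphthalen-2-yl)naphthalen-1-ol F2. O-Methylation of F2 (MeI, K2CO3, acetone) gives 23, so 22 and step 11 are bypassed.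

Step 5. Conjugate addition may be slow because the β-carbon of 11 is screened on both faces by the ortho methyl and methoxy groups of the perpendicular naphthyl ring. Electron transfer or attack at a carbonyl group could then compete.
- Fallback, setting out from 9 and 13 and returning at 14: the Grignard reagent 13 is added to the aldehyde 9 (THF, 0 °C) to give the benzhydrol (1,4,5,8-tetramethoxy-3-methylnaphthalen-2-yl)(2,4,5-trimethoxyphenyl)methanol F3. Its hydroxyl group is then replaced by Meldrum's acid 10 in an acid-catalysed substitution through the strongly stabilised diarylmethyl cation (TsOH cat., CH2Cl2, rt), which gives 14.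

Step 6. The Lewis acid may induce heterolysis of the bond between the diarylmethyl carbon and the Meldrum's acid carbon, since the cation is stabilised by two electron-rich arenes. Intermolecular acylation of the nucleophilic free positions could also outrun ring closure at a position activated by only one methoxy group.
- Fallback, setting out from 14 and returning at 15: hydrolysis and decarboxylation (pyridine/H2O, 100 °C) would give 3-(1,4,5,8-tetramethoxy-3-methylnaphthalen-2-yl)-3-(2,4,5-trimethoxyphenyl)propanoic acid F4. Treatment with (COCl)2 and catalytic DMF would give the acid chloride 3-(1,4,5,8-tetramethoxy-3-methylnaphthalen-2-yl)-3-(2,4,5-trimethoxyphenyl)propanoyl chloride F5. F5 is cyclised at low temperature with SnCl4 (CH2Cl2, −20 °C) to 15, under conditions too mild to ionise the diarylmethyl carbon.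

Step 11. Oxidative addition into the chloride next to the bulky naphthyl group may be slow, so that protodechlorination or decay of the catalyst takes over.
- Fallback, setting out from 22 and returning at 23: the polarity is reversed. Reductive lithiation of 22 with lithium 4,4'-di-tert-butylbiphenylide (THF, −78 °C) would give the aryllithium [4,5,6,8-tetramethoxy-1-(1,4,5,8-tetramethoxy-3-methylnaphthalen-2-yl)naphthalen-2-yl]lithium F6, which is quenched with MeI to give 23.

Step 13. Cleavage may be incomplete at the hindered peri ethers of half B, or the C3(A) vinylogous ester methyl group may be lost together with the peri methyl groups.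
- Fallback, setting out from 24 and returning at 25: all four ethers are cleaved on purpose with excess BBr3 (CH2Cl2, −78 °C → rt) to give 8-(5,8-dihydroxy-3-methyl-1,4-dioxo-1,4-dihydronaphthalen-2-yl)-3,5-dihydroxy-7-methylnaphthalene-1,4-dione F7. The acidic hydroxyquinone oxygen alone is then re-methylated by acid-catalysed exchange with methanol (MeOH, HCl cat., reflux). The chelated peri hydroxyls do not react under these conditions, and 25 results.

## Further compounds

F1 | step 10 | 2,4,5-trimethoxy-1-methyl-1a-(1,4,5,8-tetramethoxy-3-methylnaphthalen-2-yl)-1a,6a-dihydrocyclopropa[a]inden-6(1H)-one (racemic) | O=C1C2C(C)C2(c2c(C)c(OC)c3c(OC)ccc(OC)c3c2OC)c2c(OC)cc(OC)c(OC)c12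
F2 | step 10 | 5,7,8-trimethoxy-3-methyl-4-(1,4,5,8-tetramethoxy-3-methylnaphthalen-2-yl)naphthalen-1-ol | COc1cc(OC)c2c(-c3c(C)c(OC)c4c(OC)ccc(OC)c4c3OC)c(C)cc(O)c2c1OC
F3 | step 5 | (1,4,5,8-tetramethoxy-3-methylnaphthalen-2-yl)(2,4,5-trimethoxyphenyl)methanol (racemic) | OC(c1cc(OC)c(OC)cc1OC)c1c(C)c(OC)c2c(OC)ccc(OC)c2c1OC
F4 | step 6 | 3-(1,4,5,8-tetramethoxy-3-methylnaphthalen-2-yl)-3-(2,4,5-trimethoxyphenyl)propanoic acid (racemic) | OC(=O)CC(c1cc(OC)c(OC)cc1OC)c1c(C)c(OC)c2c(OC)ccc(OC)c2c1OC
F5 | step 6 | 3-(1,4,5,8-tetramethoxy-3-methylnaphthalen-2-yl)-3-(2,4,5-trimethoxyphenyl)propanoyl chloride (racemic) | ClC(=O)CC(c1cc(OC)c(OC)cc1OC)c1c(C)c(OC)c2c(OC)ccc(OC)c2c1OC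
F6 | step 11 | [4,5,6,8-tetramethoxy-1-(1,4,5,8-tetramethoxy-3-methylnaphthalen-2-yl)naphthalen-2-yl]lithium | COc1cc(OC)c2c(-c3c(C)c(OC)c4c(OC)ccc(OC)c4c3OC)c([Li])cc(OC)c2c1OC
F7 | step 13 | 8-(5,8-dihydroxy-3-methyl-1,4-dioxo-1,4-dihydronaphthalen-2-yl)-3,5-dihydroxy-7-methylnaphthalene-1,4-dione (half A numbering) | OC1=CC(=O)c2c(C3=C(C)C(=O)c4c(O)ccc(O)c4C3=O)c(C)cc(O)c2C1=O
A1 | alternative 1 | 3-methyl-4-(1,3,4,5-tetramethoxy-7-methylnaphthalen-8-yl)oxolane-2,5-dione (half A numbering for the aryl group; racemic) | CC1C(c2c(C)cc(OC)c3c(OC)c(OC)cc(OC)c23)C(=O)OC1=O
A2 | alternative 1 | 3-methyl-4-(1,3,4,5-tetramethoxy-7-methylnaphthalen-8-yl)-2,5-bis(trimethylsilyloxy)furan (half A numbering for the aryl group) | Cc1c(O[Si](C)(C)C)oc(O[Si](C)(C)C)c1-c1c(C)cc(OC)c2c(OC)c(OC)cc(OC)c12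
A3 | alternative 1 | p-benzoquinone | O=C1C=CC(=O)C=C1
A4 | alternative 1 | 5,8-dihydroxy-3-methyl-2-(1,3,4,5-tetramethoxy-7-methylnaphthalen-8-yl)naphthalene-1,4-dione (half A numbering for the aryl group) | COc1cc(OC)c2c(C3=C(C)C(=O)c4c(O)ccc(O)c4C3=O)c(C)cc(OC)c2c1OC
A5 | alternative 2 | {[1-methoxy-3-methyl-4-(1,4,5,8-tetramethoxy-3-methylnaphthalen-2-yl)buta-1,3-dien-1-yl]oxy}trimethylsilane | COC(O[Si](C)(C)C)=CC(C)=Cc1c(C)c(OC)c2c(OC)ccc(OC)c2c1OC
A6 | alternative 2 | 2-bromo-6-methoxy-1,4-benzoquinone | COC1=CC(=O)C=C(Br)C1=O
A7 | alternative 2 | 5-hydroxy-3-methoxy-7-methyl-8-(1,4,5,8-tetramethoxy-3-methylnaphthalen-2-yl)naphthalene-1,4-dione (half A numbering) | COC1=CC(=O)c2c(-c3c(C)c(OC)c4c(OC)ccc(OC)c4c3OC)c(C)cc(O)c2C1=O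
A8 | alternative 3 | 2-diazo-1-[2-methoxy-4-methyl-5-(1,4,5,8-tetramethoxy-3-methylnaphthalen-2-yl)phenyl]ethan-1-one | COc1cc(C)c(-c2c(C)c(OC)c3c(OC)ccc(OC)c3c2OC)cc1C(=O)C=[N+]=[N-]
A9 | alternative 3 | methoxyethyne | COC#C
A10 | alternative 3 | 3,5-dimethoxy-7-methyl-8-(1,4,5,8-tetramethoxy-3-methylnaphthalen-2-yl)naphthalen-1-ol (half A numbering) | COc1cc(O)c2c(-c3c(C)c(OC)c4c(OC)ccc(OC)c4c3OC)c(C)cc(OC)c2c1
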